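**Retrosynthetic overview**
1. The last operation removes a benzyl ether at O8 and a pivalate at O3'. Before that, the bond between C2 of the pyran-4-one ring (ring C) and C1' of the trioxygenated phenyl ring (ring B) is cut, giving a chroman-4-one (C2 and C3 still saturated) and an arylboronic acid.
2. Enabling feature: the O1–C2–C3–C4(=O) segment of ring C. At the dihydro level C3–H is α and C2–H is β to the C4 ketone, so Pd(II) can dehydrogenate it. In the resulting enone, O1 and C4=O polarise C2=C3 so that an aryl–Pd species delivers its aryl group to C2, and a second β-hydride loss restores the pyranone.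
3. Ring B half: C1' is the only C–H of the 1,2,3-trioxygenated benzene ring with no ortho substituent, so sterically controlled Ir-catalysed C–H borylation of 2,3-dimethoxyphenyl pivalate installs boron there.
4. Ring A/C half: ring C is closed by intramolecular Friedel–Crafts acylation (C4–C4a bond) of a 3-aryloxypropanoic acid. The phenol for it comes from Baeyer–Villiger (Dakin-type) oxidation of O-benzylated 2-hydroxy-3,4-dimethoxybenzaldehyde, and the three-carbon chain from β-propiolactone.
5. Ring order: rings A and B are bought as benzene rings. Ring C is closed as a dihydropyranone in step 4 and oxidised to the pyran-4-one in the key step, in the same operation that attaches ring B.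

Key step: step 7

Remark: the target has no stereocentre, stereogenic axis or stereogenic double bond. It is achiral, so the structure as drawn is reached without any stereocontrol.

**Route**

Step 1
Reactants: 1 2-hydroxy-3,4-dimethoxybenzaldehyde
Product: 2 2-(benzyloxy)-3,4-dimethoxybenzaldehyde
Conditions: BnBr (1.2 equiv), K2CO3 (1.5 equiv), DMF, 60 °C
Reagents that add atoms: benzyl bromide, BrCc1ccccc1
Why: Williamson etherification of the acidic ortho-formyl phenol; benzyl is chosen because it should survive peracid, NaH, HCl/HFIP and Pd(II)/O2 and leaves at the end by hydrogenolysis without touching the four methyl ethers.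

Step 2
Reactants: 2 2-(benzyloxy)-3,4-dimethoxybenzaldehyde
Product: 4 2-(benzyloxy)-3,4-dimethoxyphenol, via aryl formate 3 (not isolated)
Conditions: mCPBA (1.3 equiv), CH2Cl2, 0 °C to rt; aq. NaHCO3 wash; then MeOH, Et3N (cat.), rt
Reagents that add atoms: 3-chloroperbenzoic acid (mCPBA), OOC(=O)c1cccc(Cl)c1
Why: Baeyer–Villiger oxidation of an electron-rich benzaldehyde (Dakin-type), in which the aryl group, activated by the ortho benzyloxy and para methoxy groups, migrates in preference to hydride, followed by methanolysis of the aryl formate.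

Step 3
Reactants: 4 2-(benzyloxy)-3,4-dimethoxyphenol; 5 β-propiolactone
Product: 6 3-[2-(benzyloxy)-3,4-dimethoxyphenoxy]propanoic acid
Conditions: NaH (1.05 equiv), DMF, 0 °C; then 5 (1.2 equiv), rt; aq. HCl work-up
Reagents that add atoms: none
Why: SN2 opening of the β-lactone at its O–CH2 carbon (alkyl–oxygen cleavage) by the soft aryloxide should give the 3-aryloxypropanoic acid in one operation, without the elimination to acrylate that troubles 3-halopropanoates.

Step 4
Reactants: 6 3-[2-(benzyloxy)-3,4-dimethoxyphenoxy]propanoic acid
Product: 8 8-(benzyloxy)-6,7-dimethoxychroman-4-one, via acid chloride 7 (not isolated)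
Conditions: (COCl)2 (1.3 equiv), DMF (cat.), CH2Cl2, 0 °C to rt; evaporate; then (CF3)2CHOH (HFIP), rt
Reagents that add atoms: none
Why: HFIP-promoted intramolecular Friedel–Crafts acylation of the acid chloride closes the six-membered ring at the only free position ortho to the ether oxygen (also para to the 3-methoxy group), with no Lewis acid present, conditions that a plain benzyl aryl ether should tolerate.

Step 5
Reactants: 9 2,3-dimethoxyphenol
Product: 10 2,3-dimethoxyphenyl pivalate
Conditions: PivCl (1.2 equiv), Et3N (1.5 equiv), DMAP (5 mol%), CH2Cl2, 0 °C to rt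
Reagents that add atoms: pivaloyl chloride, CC(C)(C)C(=O)Cl
Why: DMAP-catalysed O-acylation; the pivalate masks the phenol through borylation and the aerobic Pd step, carries no arene C–H that could be borylated, and its bulk further shields the adjacent ring position.

Step 6
Reactants: 10 2,3-dimethoxyphenyl pivalate
Product: 12 [3,4-dimethoxy-5-(pivaloyloxy)phenyl]boronic acid, via pinacol boronate 11 (not isolated)
Conditions: [Ir(OMe)(cod)]2 (1.5 mol%), dtbpy (3 mol%), B2pin2 (0.55 equiv), THF, 80 °C; evaporate; then NaIO4 (3 equiv), NH4OAc (3 equiv), acetone/H2O, rt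
Reagents that add atoms: bis(pinacolato)diboron, CC1(C)OB(OC1(C)C)B1OC(C)(C)C(C)(C)O1; water, O
Why: Iridium-catalysed arene C–H borylation is sterically controlled and should take the only ring C–H without an ortho substituent (C5, meta to both the pivalate and the 3-methoxy group), and periodate then cleaves the pinacol to acetone, which drives the ester to the free boronic acid.

Step 7
Reactants: 8 8-(benzyloxy)-6,7-dimethoxychroman-4-one; 12 [3,4-dimethoxy-5-(pivaloyloxy)phenyl]boronic acid
Product: 14 5-[8-(benzyloxy)-6,7-dimethoxy-4-oxo-4H-chromen-2-yl]-2,3-dimethoxyphenyl pivalate, via chromone 13 (not isolated)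
Conditions: Pd(TFA)2 (15 mol%), 5-nitro-1,10-phenanthroline (20 mol%), 12 (2.5 equiv, added in portions), O2 (1 atm), DMSO, 100 °C
Reagents that add atoms: none
Why: Pd(II) enolises the C4 ketone at C3 and β-hydride elimination of a C2 hydrogen gives chromone 13; the aryl group of 12 is then transferred to Pd(II), the aryl–Pd bond adds across C2=C3 with the aryl group at C2 and Pd at C3, and the Pd enolate, after C/O-enolate equilibration, loses the remaining C2 hydrogen to give the flavone, with O2 returning Pd(0) to Pd(II) after each oxidation. The closest known reaction type is the one-pot Pd(II)-catalysed dehydrogenation/oxidative boron-Heck coupling of chroman-4-ones with arylboronic acids, a merger of aerobic Pd ketone dehydrogenation and the oxidative Heck reaction. No ring is closed here: the dihydropyranone closed in step 4 is oxidised to the 4H-pyran-4-one while ring B is attached, and no stereocentre is formed. The step needs regioselectivity for C2 over C3, secured by the polarisation of the O1–C2=C3–C4=O unit (C2 is the β-carbon and Pd ends as the stabilised C3 enolate). It also needs cross-coupling to outrun homocoupling and protodeboronation of 12, which the phenanthroline ligand, the base-free medium and portionwise excess of 12 should secure. Premature protonation of the Pd enolate is not a dead end, since the same catalyst dehydrogenates saturated chromanones, and the benzyl ether, pivalate and methyl ethers should be inert to Pd(II)/O2 in DMSO.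

Step 8
Reactants: 14 5-[8-(benzyloxy)-6,7-dimethoxy-4-oxo-4H-chromen-2-yl]-2,3-dimethoxyphenyl pivalate
Product: 16 8-hydroxy-2-(3-hydroxy-4,5-dimethoxyphenyl)-6,7-dimethoxy-4H-chromen-4-one, via monophenol 15 (not isolated)
Conditions: K2CO3 (2 equiv), MeOH/THF, rt, Ar; AcOH to neutral; then H2 (1 atm), 10% Pd/C, rt; filter
Reagents that add atoms: none
Why: Base-mediated methanolysis of the aryl pivalate followed by Pd/C hydrogenolysis of the benzyl aryl ether should free both phenols, while the aryl methyl ethers are inert to both reagents and the C2=C3 bond of the flavone, a vinylogous ester conjugated to two arenes, should not be reduced at 1 atm and room temperature.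

**Compound list**
1 | 2-hydroxy-3,4-dimethoxybenzaldehyde | O=Cc1ccc(OC)c(OC)c1O | starting material
2 | 2-(benzyloxy)-3,4-dimethoxybenzaldehyde | O=Cc1ccc(OC)c(OC)c1OCc1ccccc1 | intermediate
3 | 2-(benzyloxy)-3,4-dimethoxyphenyl formate | O=COc1ccc(OC)c(OC)c1OCc1ccccc1 | intermediate
4 | 2-(benzyloxy)-3,4-dimethoxyphenol | Oc1ccc(OC)c(OC)c1OCc1ccccc1 | intermediate
5 | β-propiolactone (oxetan-2-one) | O=C1CCO1 | starting material
6 | 3-[2-(benzyloxy)-3,4-dimethoxyphenoxy]propanoic acid | OC(=O)CCOc1ccc(OC)c(OC)c1OCc1ccccc1 | intermediate
7 | 3-[2-(benzyloxy)-3,4-dimethoxyphenoxy]propanoyl chloride | ClC(=O)CCOc1ccc(OC)c(OC)c1OCc1ccccc1 | intermediate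
8 | 8-(benzyloxy)-6,7-dimethoxychroman-4-one | O=C1CCOc2c(OCc3ccccc3)c(OC)c(OC)cc12 | intermediate
9 | 2,3-dimethoxyphenol | COc1cccc(O)c1OC | starting material
10 | 2,3-dimethoxyphenyl pivalate | COc1cccc(OC(=O)C(C)(C)C)c1OC | intermediate
11 | 2,3-dimethoxy-5-(4,4,5,5-tetramethyl-1,3,2-dioxaborolan-2-yl)phenyl pivalate | COc1cc(B2OC(C)(C)C(C)(C)O2)cc(OC(=O)C(C)(C)C)c1OC | intermediate
12 | [3,4-dimethoxy-5-(pivaloyloxy)phenyl]boronic acid | COc1cc(B(O)O)cc(OC(=O)C(C)(C)C)c1OC | intermediate
13 | 8-(benzyloxy)-6,7-dimethoxy-4H-chromen-4-one | O=c1ccoc2c(OCc3ccccc3)c(OC)c(OC)cc12 | intermediate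
14 | 5-[8-(benzyloxy)-6,7-dimethoxy-4-oxo-4H-chromen-2-yl]-2,3-dimethoxyphenyl pivalate | COc1cc(-c2cc(=O)c3cc(OC)c(OC)c(OCc4ccccc4)c3o2)cc(OC(=O)C(C)(C)C)c1OC | intermediate
15 | 8-(benzyloxy)-2-(3-hydroxy-4,5-dimethoxyphenyl)-6,7-dimethoxy-4H-chromen-4-one | COc1cc(-c2cc(=O)c3cc(OC)c(OC)c(OCc4ccccc4)c3o2)cc(O)c1OC | intermediate
16 | 8-hydroxy-2-(3-hydroxy-4,5-dimethoxyphenyl)-6,7-dimethoxy-4H-chromen-4-one | COc1cc(-c2cc(=O)c3cc(OC)c(OC)c(O)c3o2)cc(O)c1OC | target

**Totals**
Total step count: 8. Longest linear sequence: 6 steps (steps 1, 2, 3, 4, 7, 8).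

**Steps most likely to fail**

Step 7. Oxidative consumption of the electron-rich boronic acid (homocoupling, protodeboronation, phenol formation) may outrun its insertion into the electron-rich enone, or the two oxidations may not mesh under one set of conditions. The fallback separates the three events and makes the C–C bond without an oxidant. It sets out from 8 and comes back at 14. Chromanone 8 would be dehydrogenated with IBX (DMSO, 70 °C) to chromone 13, now isolated. Rhodium(I)-catalysed conjugate addition of 12 to 13 ([Rh(OH)(cod)]2, dioxane/H2O, 60 °C) would give the racemic flavanone 5-[8-(benzyloxy)-6,7-dimethoxy-4-oxochroman-2-yl]-2,3-dimethoxyphenyl pivalate F1. Its stereocentre is erased when DDQ (dioxane, 100 °C) dehydrogenates it to 14.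

Step 4. The uncatalysed acylation may stall, because the ring carbon is activated only by the ortho ether oxygen and by a para methoxy group that its two neighbours twist out of conjugation; forcing it with stronger acid would start loss or migration of the benzyl group. The fallback builds the ketone without any electrophilic aromatic acylation. It sets out from 4 and comes back at 8. Magnesium-mediated ortho-formylation of 4 (MgCl2, Et3N, paraformaldehyde, MeCN, reflux) would give 3-(benzyloxy)-2-hydroxy-4,5-dimethoxybenzaldehyde F2. Addition of vinylmagnesium bromide (2.5 equiv, THF, −78 to 0 °C) would give racemic 1-[3-(benzyloxy)-2-hydroxy-4,5-dimethoxyphenyl]prop-2-en-1-ol F3. MnO2 (CH2Cl2, rt) would oxidise it to the aryl vinyl ketone 1-[3-(benzyloxy)-2-hydroxy-4,5-dimethoxyphenyl]prop-2-en-1-one F4, which should close in the flask by intramolecular oxa-Michael addition of the phenol (cat. Et3N if needed) to 8.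

Step 3. The aryloxide may attack the lactone at the acyl carbon, and the product carboxylate may oligomerise the lactone, eroding the conversion to the acid. The fallback replaces lactone opening by alkylation and oxidation. It sets out from 4 and comes back at 6. Alkylation of 4 with 3-bromopropan-1-ol (K2CO3, DMF, 70 °C) would give 3-[2-(benzyloxy)-3,4-dimethoxyphenoxy]propan-1-ol F5. Oxidation of the primary alcohol (TEMPO cat., PhI(OAc)2, MeCN/H2O, rt) would give acid 6.

**Further compounds**
F1 | step 7 | 5-[8-(benzyloxy)-6,7-dimethoxy-4-oxochroman-2-yl]-2,3-dimethoxyphenyl pivalate (racemic) | COc1cc(C2CC(=O)c3cc(OC)c(OC)c(OCc4ccccc4)c3O2)cc(OC(=O)C(C)(C)C)c1OC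
F2 | step 4 | 3-(benzyloxy)-2-hydroxy-4,5-dimethoxybenzaldehyde | O=Cc1cc(OC)c(OC)c(OCc2ccccc2)c1O
F3 | step 4 | 1-[3-(benzyloxy)-2-hydroxy-4,5-dimethoxyphenyl]prop-2-en-1-ol (racemic) | C=CC(O)c1cc(OC)c(OC)c(OCc2ccccc2)c1O
F4 | step 4 | 1-[3-(benzyloxy)-2-hydroxy-4,5-dimethoxyphenyl]prop-2-en-1-one | C=CC(=O)c1cc(OC)c(OC)c(OCc2ccccc2)c1O
F5 | step 3 | 3-[2-(benzyloxy)-3,4-dimethoxyphenoxy]propan-1-ol | OCCCOc1ccc(OC)c(OC)c1OCc1ccccc1
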